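**Retrosynthetic overview**
1. Target 17 ⇐ ovatodiolide 16 by a late singlet-oxygen ene reaction at the isolated trisubstituted olefin (sets C5–OOH and the 4-methylene group).
2. 16 ⇐ seco enal–allylboronate 14 by a macrocyclising allylboration/lactonisation; the 14-membered ring and the trans α-methylene lactone form together (second and third rings).
3. 14 ⇐ butenolide bromide 11 + vinyl iodide/allylboronate 4 by sp3–sp2 Negishi coupling, then unmasking of the enal.
4. 11 (first ring) ⇐ cyclopropenone 10 + aldehyde 7 by a chiral-phosphine-catalysed two-atom ring expansion (C=O inserted into the acyl C–C bond of the three-membered ring; sets C10).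
5. 4, 7, 10 ⇐ hexa-1,5-diyne, (E)-3-methylpent-2-en-4-yn-1-ol, 4-bromobut-1-yne.

Assumption: locants are those of ovatodiolide (C1 ring-fusion CH, C14 and C10 the two lactone O–CH carbons, C5 the hydroperoxy carbon; target = 1R,5R,10R,14S), and the enantiomer of the threonine-derived phosphine is chosen to give the 10R butenolide.

**Route**

Step 1
Reactants: 1 hexa-1,5-diyne
Product: 2 (E)-1-iodo-2-methylhex-1-en-5-yne
Conditions: 1 (3 equiv), Me3Al, Cp2ZrCl2 (20 mol %), CH2Cl2, 0 °C→rt; then I2, THF, −30→0 °C
Reagents that add atoms: trimethylaluminium C[Al](C)C; iodine II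
Why: Zr-catalysed Negishi carboalumination adds Me–Al syn across one terminal alkyne (Me to the internal carbon) and iodinolysis with retention gives the E-iodoalkene; the excess of diyne keeps double addition low.

Step 2
Reactants: 2 (E)-1-iodo-2-methylhex-1-en-5-yne
Product: 3 methyl (E)-7-iodo-6-methylhept-6-en-2-ynoate
Conditions: LiHMDS, THF, −78 °C; ClCO2Me, −78→0 °C
Reagents that add atoms: methyl chloroformate COC(=O)Cl
Why: Acetylide C-acylation; the amide base deprotonates the alkyne without I/Li exchange at the vinyl iodide.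

Step 3
Reactants: 3 methyl (E)-7-iodo-6-methylhept-6-en-2-ynoate
Product: 4 methyl (2Z,6E)-7-iodo-6-methyl-2-[(4,4,5,5-tetramethyl-1,3,2-dioxaborolan-2-yl)methyl]hepta-2,6-dienoate
Conditions: DIBAL-H, HMPA–THF, 0 °C; then ICH2Bpin, 0 °C→rt
Reagents that add atoms: 2-(iodomethyl)-4,4,5,5-tetramethyl-1,3,2-dioxaborolane ICB1OC(C)(C)C(C)(C)O1
Why: Conjugate syn-hydroalumination of the ynoate (Tsuda–Saegusa) puts the chain cis to the ester, and borylmethylation of the α-alumino enoate with retention gives a Hall-type 2-alkoxycarbonyl allylboronate with the chain trans to CH2B.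

Step 4
Reactants: 5 (E)-3-methylpent-2-en-4-yn-1-ol
Product: 6 triethyl{[(E)-3-methylpent-2-en-4-yn-1-yl]oxy}silane
Conditions: TESCl, imidazole, CH2Cl2, 0 °C
Reagents that add atoms: chlorotriethylsilane CC[Si](Cl)(CC)CC
Why: Silylation of the primary allylic alcohol; the TES group keeps the OH from trapping the ketene intermediate of step 7 and is later converted directly into the aldehyde.

Step 5
Reactants: 6 triethyl{[(E)-3-methylpent-2-en-4-yn-1-yl]oxy}silane
Product: 7 (E)-3-methyl-5-(triethylsilyloxy)pent-3-enal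
Conditions: Cy2BH (from BH3·SMe2 and cyclohexene), THF, 0 °C; then 30% H2O2, pH 7 buffer, 0 °C
Reagents that add atoms: hydrogen peroxide OO
Why: Anti-Markovnikov hydroboration of the terminal alkyne by a dialkylborane (the trisubstituted alkene is untouched) and buffered oxidation give the aldehyde; kinetic α-protonation of the dienol keeps the E-olefin out of conjugation.

Step 6
Reactants: 8 4-bromobut-1-yne
Product: 10 2-(2-bromoethyl)cycloprop-2-en-1-one, via 1-(2-bromoethyl)-3,3-difluorocycloprop-1-ene 9 (not isolated)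
Conditions: TMSCF2Br, n-Bu4NBr (cat.), toluene, 110 °C (sealed); then wet SiO2, CH2Cl2, rt
Reagents that add atoms: (bromodifluoromethyl)trimethylsilane C[Si](C)(C)C(F)(F)Br; water O
Why: [2+1] addition of difluorocarbene to the alkyne, then hydrolysis of the gem-difluoride to the cyclopropenone; no alkene is present and the bromide-only carbene source avoids halide scrambling.

Step 7
Reactants: 10 2-(2-bromoethyl)cycloprop-2-en-1-one; 7 (E)-3-methyl-5-(triethylsilyloxy)pent-3-enal
Product: 11 (5R)-3-(2-bromoethyl)-5-[(E)-2-methyl-4-(triethylsilyloxy)but-2-en-1-yl]furan-2(5H)-one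
Conditions: threonine-derived phosphine–thiourea, Ph2PCH2CH(NHC(S)NHAr)CH(CH3)OTBDPS, Ar = 3,5-(CF3)2C6H3 (10 mol %, used as whichever enantiomer delivers (5R)-11), toluene, −20 °C, slow addition of 10
Reagents that add atoms: none
Why: Proposed new method: enantioselective phosphine-catalysed ring expansion of a mono-alkyl cyclopropenone by an enolisable aliphatic aldehyde — the phosphine adds to the unsubstituted ring CH of 10, the ring opens to an α-ketenyl phosphonium ylide, the ylide carbon adds to the aldehyde held by the thiourea N–H (this C–C bond sets C10 as R), the alkoxide closes onto the ketene and β-elimination of the phosphine leaves the butenolide (net C=O insertion into the ring acyl C–C bond, 3→5 ring, with α-alkyl/β-H/γ-alkyl regiochemistry fixed by the site of P attack); closest known reaction type: the achiral PMe3-catalysed (3+2) ring-opening annulation of diaryl cyclopropenones with aryl aldehydes, and chiral bifunctional-phosphine annulations of allenoates.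

Step 8
Reactants: 11 (5R)-3-(2-bromoethyl)-5-[(E)-2-methyl-4-(triethylsilyloxy)but-2-en-1-yl]furan-2(5H)-one; 4 methyl (2Z,6E)-7-iodo-6-methyl-2-[(pinacolboryl)methyl]hepta-2,6-dienoate
Product: 13 methyl (2Z,6E)-6-methyl-9-{(5R)-5-[(E)-2-methyl-4-(triethylsilyloxy)but-2-en-1-yl]-2-oxo-2,5-dihydrofuran-3-yl}-2-[(pinacolboryl)methyl]nona-2,6-dienoate, via {2-[(5R)-5-[(E)-2-methyl-4-(triethylsilyloxy)but-2-en-1-yl]-2-oxo-2,5-dihydrofuran-3-yl]ethyl}zinc bromide 12 (not isolated)
Conditions: Zn dust, LiCl, THF, 45 °C; then 4, Pd(OAc)2/SPhos (cat.), THF, rt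
Reagents that add atoms: none
Why: Zinc insertion into the primary bromide and Negishi sp3–sp2 coupling with retention of the E-olefin; the alkylzinc leaves the butenolide, silyl ether and the unactivated Hall-type allylboronate alone, and 11 carries no second vinyl halide.

Step 9
Reactants: 13 (TES ether from step 8)
Product: 14 methyl (2Z,6E)-6-methyl-9-{(5R)-5-[(E)-2-methyl-4-oxobut-2-en-1-yl]-2-oxo-2,5-dihydrofuran-3-yl}-2-[(pinacolboryl)methyl]nona-2,6-dienoate
Conditions: IBX (3 equiv), DMSO, rt
Reagents that add atoms: none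
Why: IBX/DMSO cleaves the primary TES ether and oxidises the liberated allylic alcohol in one pot to the E-enal under neutral conditions; the deactivated allylboronate does not react with the aldehyde at rt.

Step 10
Reactants: 14 (seco enal–allylboronate)
Product: 16 (−)-ovatodiolide (1R,10R,14S), via the macrocyclic homoallylic pinacol borate methyl ester 15 (not isolated)
Conditions: Sc(OTf)3 (10 mol %), toluene (1 mM, syringe pump), rt; then TsOH (cat.)
Reagents that add atoms: none
Why: Intramolecular Lewis-acid-catalysed allylboration through a closed chair transition state, then lactonisation; the boronate geometry (chain trans to CH2B) with the enal substituent equatorial gives the anti adduct and hence the trans lactone, and the C10 centre with the two E-olefins is expected to direct the chair to the face giving 1R,14S (macrocyclic control).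

Step 11
Reactants: 16 (−)-ovatodiolide
Product: 17 4-methylene-5β-hydroperoxyovatodiolide (1R,5R,10R,14S)
Conditions: O2, hν (white LED), TPP (cat.), CH2Cl2, 0 °C
Reagents that add atoms: oxygen O=O
Why: Schenck ene reaction at the electron-rich isolated C4=C5 olefin (the other trisubstituted olefin is deactivated by the allylic lactone oxygen); H is taken from the methyl on the disubstituted side (cis effect) to give the 4-methylene group, and O2 is expected to add from the exposed outer face to set 5R.

**Compound list**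
1 | hexa-1,5-diyne | C#CCCC#C | starting material
2 | (E)-1-iodo-2-methylhex-1-en-5-yne | I/C=C(\C)CCC#C | intermediate
3 | methyl (E)-7-iodo-6-methylhept-6-en-2-ynoate | COC(=O)C#CCC/C(C)=C/I | intermediate
4 | methyl (2Z,6E)-7-iodo-6-methyl-2-[(pinacolboryl)methyl]hepta-2,6-dienoate | COC(=O)/C(CB1OC(C)(C)C(C)(C)O1)=C\CC/C(C)=C/I | intermediate
5 | (E)-3-methylpent-2-en-4-yn-1-ol | C#C/C(C)=C/CO | starting material
6 | triethyl{[(E)-3-methylpent-2-en-4-yn-1-yl]oxy}silane | C#C/C(C)=C/CO[Si](CC)(CC)CC | intermediate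
7 | (E)-3-methyl-5-(triethylsilyloxy)pent-3-enal | O=CC/C(C)=C/CO[Si](CC)(CC)CC | intermediate
8 | 4-bromobut-1-yne | BrCCC#C | starting material
9 | 1-(2-bromoethyl)-3,3-difluorocycloprop-1-ene | FC1(F)C=C1CCBr | intermediate
10 | 2-(2-bromoethyl)cycloprop-2-en-1-one | O=C1C=C1CCBr | intermediate
11 | (5R)-3-(2-bromoethyl)-5-[(E)-2-methyl-4-(triethylsilyloxy)but-2-en-1-yl]furan-2(5H)-one | CC[Si](CC)(CC)OC/C=C(\C)C[C@@H]1C=C(CCBr)C(=O)O1 | intermediate
12 | {2-[(5R)-5-[(E)-2-methyl-4-(triethylsilyloxy)but-2-en-1-yl]-2-oxo-2,5-dihydrofuran-3-yl]ethyl}zinc bromide | CC[Si](CC)(CC)OC/C=C(\C)C[C@@H]1C=C(CC[Zn]Br)C(=O)O1 | intermediate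
13 | methyl (2Z,6E)-6-methyl-9-{(5R)-5-[(E)-2-methyl-4-(triethylsilyloxy)but-2-en-1-yl]-2-oxo-2,5-dihydrofuran-3-yl}-2-[(pinacolboryl)methyl]nona-2,6-dienoate | CC[Si](CC)(CC)OC/C=C(\C)C[C@@H]1C=C(CC/C=C(\C)CC/C=C(\C(=O)OC)CB2OC(C)(C)C(C)(C)O2)C(=O)O1 | intermediate
14 | methyl (2Z,6E)-6-methyl-9-{(5R)-5-[(E)-2-methyl-4-oxobut-2-en-1-yl]-2-oxo-2,5-dihydrofuran-3-yl}-2-[(pinacolboryl)methyl]nona-2,6-dienoate | O=C/C=C(\C)C[C@@H]1C=C(CC/C=C(\C)CC/C=C(\C(=O)OC)CB2OC(C)(C)C(C)(C)O2)C(=O)O1 | intermediate
15 | macrocyclic homoallylic pinacol borate (14-O-Bpin, methyl 2-propenoate at C1, butenolide intact; 1R,10R,14S) | COC(=O)C(=C)[C@H]1CC/C(C)=C/CCC2=C[C@@H](C/C(C)=C/[C@@H]1OB3OC(C)(C)C(C)(C)O3)OC2=O | intermediate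
16 | (−)-ovatodiolide (1R,10R,14S) | C=C1C(=O)O[C@H]2/C=C(\C)C[C@@H]3C=C(CC/C=C(\C)CC[C@H]12)C(=O)O3 | intermediate
17 | 4-methylene-5β-hydroperoxyovatodiolide (1R,5R,10R,14S) | C=C1C(=O)O[C@H]2/C=C(\C)C[C@@H]3C=C(CC[C@@H](OO)C(=C)CC[C@H]12)C(=O)O3 | target

**Totals**
Total steps: 11. Longest linear sequence: 7 (steps 4, 5, 7, 8, 9, 10, 11).

**Three steps most likely to fail**

Step 7 (the new ring expansion). The ylide may enolise or isomerise the β,γ-unsaturated aldehyde 7, Wittig-type loss of phosphine oxide may compete, and the ee is untested. The fallback uses known chemistry, sets out from 7 and comes back at 11. Vinylmagnesium bromide adds to 7 to give racemic (E)-5-methyl-7-(triethylsilyloxy)hepta-1,5-dien-3-ol F1. Lipase (CAL-B, vinyl acetate) kinetic resolution acylates the S enantiomer and leaves (R)-(E)-5-methyl-7-(triethylsilyloxy)hepta-1,5-dien-3-ol F2. DCC/DMAP esterification with 4-bromo-2-methylenebutanoic acid F3 (made by BBr3 opening of commercial α-methylene-γ-butyrolactone) gives the diene ester (R)-(E)-5-methyl-7-(triethylsilyloxy)hepta-1,5-dien-3-yl 4-bromo-2-methylenebutanoate F4. Ring-closing metathesis with Grubbs II (toluene, 80 °C) closes the butenolide and gives 11.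

Step 10 (macrocyclisation). Oligomerisation is possible, and the facial selectivity relative to C10 rests on macrocyclic control that is not proven. The fallback sets out from 11 and 4 and comes back at 16. IBX/DMSO turns 11 into the bromo enal (5R)-3-(2-bromoethyl)-5-[(E)-2-methyl-4-oxobut-2-en-1-yl]furan-2(5H)-one F5. Sc(OTf)3-catalysed intermolecular allylboration/lactonisation of F5 with 4 gives the trans α-methylene lactone bearing the bromoethyl butenolide and the iodoalkene F6. Both trans diastereomers with respect to C10 form and are separated (a BINOL-phosphoric acid catalyst can be tried to bias the ratio). Intramolecular Ni-catalysed reductive alkyl bromide/vinyl iodide coupling (NiI2·glyme, dtbbpy, Mn, DMA, 2 mM) then closes the 14-membered ring at C5–C6 and gives 16.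

Step 11 (photooxygenation). The tertiary hydroperoxide from H abstraction at C6, the 5α epimer and attack at the other olefin all compete. The fallback sets out from 16 and comes back at 17. Ene-type chlorination (Ca(OCl)2, CO2, CH2Cl2/H2O, 0 °C) at the electron-rich isolated olefin gives 5-chloro-4-methylene-4,5-dihydro-ovatodiolide F7 with the exocyclic methylene fixed by the ionic mechanism. Silver-assisted substitution (AgOTf, anhydrous H2O2 in Et2O, −20 °C) gives 17 after separation of the C5 epimer.

**Further compounds**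
F1 | step 7 | (E)-5-methyl-7-(triethylsilyloxy)hepta-1,5-dien-3-ol (racemic) | C=CC(O)C/C(C)=C/CO[Si](CC)(CC)CC
F2 | step 7 | (R)-(E)-5-methyl-7-(triethylsilyloxy)hepta-1,5-dien-3-ol | C=C[C@H](O)C/C(C)=C/CO[Si](CC)(CC)CC
F3 | step 7 | 4-bromo-2-methylenebutanoic acid | C=C(CCBr)C(=O)O
F4 | step 7 | (R)-(E)-5-methyl-7-(triethylsilyloxy)hepta-1,5-dien-3-yl 4-bromo-2-methylenebutanoate | C=C(CCBr)C(=O)O[C@@H](C=C)C/C(C)=C/CO[Si](CC)(CC)CC
F5 | step 10 | (5R)-3-(2-bromoethyl)-5-[(E)-2-methyl-4-oxobut-2-en-1-yl]furan-2(5H)-one | O=C/C=C(\C)C[C@@H]1C=C(CCBr)C(=O)O1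
F6 | step 10 | trans α-methylene-γ-butyrolactone with (E)-5-iodo-4-methylpent-4-enyl at C1 and the bromoethyl butenolide side chain at C14 (1R,10R,14S) | C=C1C(=O)O[C@@H](/C=C(\C)C[C@@H]2C=C(CCBr)C(=O)O2)[C@@H]1CC/C(C)=C/I
F7 | step 11 | 5-chloro-4-methylene-4,5-dihydro-ovatodiolide (C5 epimers) | C=C1C(=O)O[C@H]2/C=C(\C)C[C@@H]3C=C(CCC(Cl)C(=C)CC[C@H]12)C(=O)O3
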